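**Strategy.** Everything rests on cutting ring B at C1'–C6' and C2'–C3'. Ring B is a resorcinol whose prenyl carbon C3' lies between O2' and O4' and whose C1' carries the future C3–C4 unit, which is the substitution pattern of a 2-prenyl-4-alkylcyclohexane-1,3-dione. A single Michael–Claisen annulation therefore builds the carbocycle with both oxygens, the prenyl group and the two-carbon arm in place, so ring B never needs an aromatic C-prenylation. Its precursors are trimethyl ethane-1,1,2-tricarboxylate and 7-methylocta-1,6-dien-3-one. Afterwards the arm lactonises onto O2' (differentiating it from O4'), the ring is dehydrogenated, and the arm acylates a lithiated diprenylphloroglucinol (ring A) before C2 is inserted.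

Key step: step 3

Remarks on the chemistry:
- Abbreviations: prenyl = 3-methylbut-2-en-1-yl, MOM = methoxymethyl, THP = tetrahydro-2H-pyran-2-yl. Locants C1'–C6', O2' and O4' are those of ring B in the target.
- The annulation partners and product balance (C8H12O6 + C9H14O = C16H22O6 + CH4O) and are used as drawn. The side-arm ester is a third possible acyl acceptor, reachable from C5' through a five-membered transition state; step 3 deals with this.
- The vinyl ketone is made by a regiochemically unambiguous two-step route (Grignard addition to acrolein, then oxidation).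
- Assumption: enaminone 27 is drawn as the E isomer; the geometry of this push–pull alkene has no bearing on step 15.

**Step 1**
Reactants: 1 5-bromo-2-methylpent-2-ene; 2 acrolein (prop-2-enal)
Product: 4 7-methylocta-1,6-dien-3-ol (racemic), via Grignard reagent 3 (not isolated)
Conditions: Mg, I2 (cat.), THF, 40 °C; then 2, −78 °C to 0 °C; sat. aq. NH4Cl
Reagents that add atoms: none
Why: Grignard 1,2-addition to the aldehyde of acrolein should give the vinyl carbinol with the chain fixed regiochemically; the carbinol centre is racemic and is oxidised away in step 2.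

**Step 2**
Reactants: 4 7-methylocta-1,6-dien-3-ol
Product: 5 7-methylocta-1,6-dien-3-one
Conditions: Dess–Martin periodinane, CH2Cl2, 0 °C to rt; used without delay
Reagents that add atoms: none
Why: Dess–Martin oxidation of a secondary allylic alcohol is neutral and fast and should deliver the polymerisation-prone vinyl ketone without touching the trisubstituted alkene.

**Step 3**
Reactants: 5 7-methylocta-1,6-dien-3-one; 6 trimethyl ethane-1,1,2-tricarboxylate
Product: 8 methyl 1-(2-methoxy-2-oxoethyl)-3-prenyl-2,4-dioxocyclohexane-1-carboxylate (racemic), via Michael adduct 7 (not isolated)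
Conditions: NaOMe (0.1 equiv), MeOH, 0 °C; then NaOMe (1.1 equiv), reflux; cold 1 M HCl to pH 3
Reagents that add atoms: none
Why: Methoxide forms the tertiary malonate anion of 6, which adds in a 1,4 sense to vinyl ketone 5 (C1'–C6'); keto triester 7 then equilibrates between its enolates and the C3' enolate acylates itself on one of the two geminal ester carbonyls with loss of methoxide (C2'–C3'). The closest known reaction type is the dimedone-type Michael–Claisen annulation of a malonate with an enone. The ring closes in a 6-(enolexo)-exo-trig mode. C1' and C3' become stereocentres without control (racemic, C3' epimerised through the enol) and both are erased when ring B is aromatised, so none needs to be set. The selectivity required is closure from C3' onto a geminal ester instead of closure from C5', which could reach the side-arm ester through a five-membered transition state (a 2-acylcyclopentanone) or a geminal ester only through a four-membered one; all Claisen modes are reversible in NaOMe/MeOH, the two malonate-type esters are the more electrophilic acceptors, and only the cyclohexane-1,3-dione is drained irreversibly as its vinylogous carboxylate, the most acidic species available. Keeping the base catalytic and cold during the Michael stage should limit polymerisation of 5.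

**Step 4**
Reactants: 8 methyl 1-(2-methoxy-2-oxoethyl)-3-prenyl-2,4-dioxocyclohexane-1-carboxylate
Product: 10 2-(3-prenyl-2,4-dioxocyclohexyl)acetic acid (racemic), via diacid 9 (not isolated)
Conditions: NaOH (4 equiv), MeOH/H2O, reflux; then 1 M HCl to pH 3, 50 °C
Reagents that add atoms: sodium hydroxide, [Na+].[OH-]
Why: Saponification of both esters followed by acidification should trigger β-keto acid decarboxylation at C1' (as in the dimedone sequence), the dione being shielded as its enolate in the basic stage and the short pH 3 finish being too mild to add the enol across the prenyl double bond.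

**Step 5**
Reactants: 10 2-(3-prenyl-2,4-dioxocyclohexyl)acetic acid
Product: 11 7-prenyl-3,3a,4,5-tetrahydro-1-benzofuran-2,6-dione (racemic enol lactone)
Conditions: EDC·HCl, DMAP (cat.), CH2Cl2 (0.05 M), 0 °C to rt
Reagents that add atoms: none
Why: Carbodiimide-mediated O-acylation of a cyclohexane-1,3-dione enol (enol ester formation) is intramolecular here, and only O2' can reach the arm through a five-membered ring, so O2' becomes the lactone oxygen while C4' stays a ketone.

**Step 6**
Reactants: 11 7-prenyl-3,3a,4,5-tetrahydro-1-benzofuran-2,6-dione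
Product: 14 6-hydroxy-7-prenyl-1-benzofuran-2(3H)-one, via silyl dienol ether 12 (not isolated), via aryl silyl ether 13 (not isolated)
Conditions: TMSOTf, Et3N, CH2Cl2, 0 °C; evaporate, pentane, filter; DDQ (1.0 equiv), 2,6-lutidine, CH2Cl2, 0 °C; aq. citric acid
Reagents that add atoms: none
Why: This is a ketone dehydrogenation through the silyl enol ether with DDQ, in which soft enolisation should silylate only the C4' ketone (not the lactone), either dienol ether regioisomer is a cyclohexa-1,3-diene that DDQ aromatises to the same aryl silyl ether before the oxidant can attack the prenyl group, and work-up hydrolyses the aryl TMS ether.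

**Step 7**
Reactants: 14 6-hydroxy-7-prenyl-1-benzofuran-2(3H)-one
Product: 15 7-prenyl-6-(THP-oxy)-1-benzofuran-2(3H)-one (racemic)
Conditions: 3,4-dihydro-2H-pyran, pyridinium p-toluenesulfonate (cat.), CH2Cl2, rt
Reagents that add atoms: 3,4-dihydro-2H-pyran, C1=COCCC1
Why: Acid-catalysed THP acetal formation should protect the only free phenol (O4') without base, so the acidic lactone CH2 is not alkylated, and the catalyst is too weak to cyclise the ortho prenyl group; the acetal carbon forms as a racemate.

**Step 8**
Reactants: 15 7-prenyl-6-(THP-oxy)-1-benzofuran-2(3H)-one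
Product: 17 methyl 2-[2-methoxy-3-prenyl-4-(THP-oxy)phenyl]acetate (racemic), via sodium phenoxide 16 (not isolated)
Conditions: NaOMe (1.05 equiv), MeOH, 0 °C to rt; then MeI, DMF, rt
Reagents that add atoms: sodium methoxide, C[O-].[Na+]; iodomethane, CI
Why: Methanolysis of the aryl ester (lactone) is driven by release of the O2' phenoxide, which is then the only nucleophilic oxygen and should be O-methylated by MeI (Williamson ether synthesis).

**Step 9**
Reactants: 17 methyl 2-[2-methoxy-3-prenyl-4-(THP-oxy)phenyl]acetate
Product: 18 N-methoxy-N-methyl-2-[2-methoxy-3-prenyl-4-(THP-oxy)phenyl]acetamide (racemic)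
Conditions: MeNH(OMe)·HCl, i-PrMgCl, THF, −20 °C to 0 °C
Reagents that add atoms: N,O-dimethylhydroxylamine hydrochloride, CNOC.Cl
Why: Aminolysis of the methyl ester by the magnesium amide of N,O-dimethylhydroxylamine should give the Weinreb amide directly and leaves acetal, aryl ether and alkene untouched.

**Step 10**
Reactants: 19 phloroglucinol
Product: 20 1,3,5-tris(methoxymethoxy)benzene
Conditions: NaH, MOMCl, DMF, 0 °C to rt
Reagents that add atoms: chloromethyl methyl ether, COCCl
Why: Threefold Williamson O-alkylation with the hard electrophile MOMCl should install the groups that later direct every ring lithiation and are removed together by mild acid.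

**Step 11**
Reactants: 20 1,3,5-tris(methoxymethoxy)benzene
Product: 22 1,3,5-tris(methoxymethoxy)-2-prenylbenzene, via aryllithium 21 (not isolated)
Conditions: n-BuLi, THF, 0 °C; CuI (cat.), prenyl bromide, −78 °C to rt
Reagents that add atoms: 1-bromo-3-methylbut-2-ene, CC(C)=CCBr
Why: Directed ortho-metalation between two OMOM groups followed by CuI-catalysed SN2 allylation should give the linear prenyl arene.

**Step 12**
Reactants: 22 1,3,5-tris(methoxymethoxy)-2-prenylbenzene
Product: 24 1,3,5-tris(methoxymethoxy)-2,4-diprenylbenzene, via aryllithium 23 (not isolated)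
Conditions: n-BuLi, THF, 0 °C; CuI (cat.), prenyl bromide, −78 °C to rt
Reagents that add atoms: 1-bromo-3-methylbut-2-ene, CC(C)=CCBr
Why: A second directed ortho-metalation/allylation works on two equivalent ring positions, each flanked by two OMOM groups, so one regioisomer is expected, and coordination-assisted ring lithiation should outrun deprotonation of the benzylic–allylic CH2.

**Step 13**
Reactants: 24 1,3,5-tris(methoxymethoxy)-2,4-diprenylbenzene; 18 N-methoxy-N-methyl-2-[2-methoxy-3-prenyl-4-(THP-oxy)phenyl]acetamide
Product: 26 2-[2-methoxy-3-prenyl-4-(THP-oxy)phenyl]-1-[2,4,6-tris(methoxymethoxy)-3,5-diprenylphenyl]ethan-1-one (racemic), via aryllithium 25 (not isolated)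
Conditions: 24 (1.3 equiv), n-BuLi, THF, 0 °C; then 18, −78 °C to 0 °C; H2O
Reagents that add atoms: none
Why: Directed ortho-metalation of the last ring position and Weinreb ketone synthesis should give the deoxybenzoin, since the chelated tetrahedral adduct stops at the ketone stage and low temperature favours addition over deprotonation of the amide CH2.

**Step 14**
Reactants: 26 deoxybenzoin from step 13
Product: 27 (E)-3-(dimethylamino)-2-[2-methoxy-3-prenyl-4-(THP-oxy)phenyl]-1-[2,4,6-tris(methoxymethoxy)-3,5-diprenylphenyl]prop-2-en-1-one (racemic)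
Conditions: Me2NCH(OMe)2, toluene, 95 °C
Reagents that add atoms: N,N-dimethylformamide dimethyl acetal, COC(OC)N(C)C
Why: Condensation of the doubly activated CH2 with the amide acetal (enaminone formation) supplies C2 under neutral conditions that spare acetals and prenyl groups.

**Step 15**
Reactants: 27 enaminone from step 14
Product: 29 5,7-dihydroxy-3-(4-hydroxy-2-methoxy-3-prenylphenyl)-6,8-diprenyl-4H-chromen-4-one (target), via deprotected enaminone 28 (not isolated)
Conditions: HCl (1 M) in MeOH, 45 °C
Reagents that add atoms: none
Why: Acid-catalysed transacetalisation to methanol removes the three MOM groups and the THP group, and a freed ortho phenol of ring A adds to the enaminone and expels dimethylamine (chromone ring closure); the two ortho phenols are equivalent, so one isoflavone should form, and dilute acid at moderate temperature is chosen to spare the prenyl groups.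

**Compound list**
1 | 5-bromo-2-methylpent-2-ene | CC(C)=CCCBr | starting material
2 | acrolein | C=CC=O | starting material
3 | (4-methylpent-3-en-1-yl)magnesium bromide (not isolated) | CC(C)=CCC[Mg]Br | intermediate
4 | 7-methylocta-1,6-dien-3-ol (racemic) | C=CC(O)CCC=C(C)C | intermediate
5 | 7-methylocta-1,6-dien-3-one | C=CC(=O)CCC=C(C)C | intermediate
6 | trimethyl ethane-1,1,2-tricarboxylate | COC(=O)CC(C(=O)OC)C(=O)OC | starting material
7 | trimethyl 9-methyl-5-oxodec-8-ene-1,2,2-tricarboxylate (Michael adduct, not isolated) | COC(=O)CC(CCC(=O)CCC=C(C)C)(C(=O)OC)C(=O)OC | intermediate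
8 | methyl 1-(2-methoxy-2-oxoethyl)-3-prenyl-2,4-dioxocyclohexane-1-carboxylate (racemic, enolisable) | COC(=O)CC1(C(=O)OC)CCC(=O)C(CC=C(C)C)C1=O | intermediate
9 | 1-(carboxymethyl)-3-prenyl-2,4-dioxocyclohexane-1-carboxylic acid (racemic, not isolated) | OC(=O)CC1(C(=O)O)CCC(=O)C(CC=C(C)C)C1=O | intermediate
10 | 2-(3-prenyl-2,4-dioxocyclohexyl)acetic acid (racemic, enolisable) | OC(=O)CC1CCC(=O)C(CC=C(C)C)C1=O | intermediate
11 | 7-prenyl-3,3a,4,5-tetrahydro-1-benzofuran-2,6-dione (racemic) | O=C1CC2CCC(=O)C(CC=C(C)C)=C2O1 | intermediate
12 | 7-prenyl-6-(trimethylsilyloxy)-3a,4-dihydro-1-benzofuran-2(3H)-one (racemic, not isolated) | C[Si](C)(C)OC1=CCC2CC(=O)OC2=C1CC=C(C)C | intermediate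
13 | 7-prenyl-6-(trimethylsilyloxy)-1-benzofuran-2(3H)-one (not isolated) | C[Si](C)(C)Oc1ccc2CC(=O)Oc2c1CC=C(C)C | intermediate
14 | 6-hydroxy-7-prenyl-1-benzofuran-2(3H)-one | Oc1ccc2CC(=O)Oc2c1CC=C(C)C | intermediate
15 | 7-prenyl-6-(THP-oxy)-1-benzofuran-2(3H)-one (racemic) | O=C1Cc2ccc(OC3CCCCO3)c(CC=C(C)C)c2O1 | intermediate
16 | sodium 6-(2-methoxy-2-oxoethyl)-2-prenyl-3-(THP-oxy)phenolate (racemic, not isolated) | COC(=O)Cc1ccc(OC2CCCCO2)c(CC=C(C)C)c1[O-].[Na+] | intermediate
17 | methyl 2-[2-methoxy-3-prenyl-4-(THP-oxy)phenyl]acetate (racemic) | COC(=O)Cc1ccc(OC2CCCCO2)c(CC=C(C)C)c1OC | intermediate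
18 | N-methoxy-N-methyl-2-[2-methoxy-3-prenyl-4-(THP-oxy)phenyl]acetamide (racemic) | CON(C)C(=O)Cc1ccc(OC2CCCCO2)c(CC=C(C)C)c1OC | intermediate
19 | phloroglucinol | Oc1cc(O)cc(O)c1 | starting material
20 | 1,3,5-tris(methoxymethoxy)benzene | COCOc1cc(OCOC)cc(OCOC)c1 | intermediate
21 | [2,4,6-tris(methoxymethoxy)phenyl]lithium (not isolated) | [Li]c1c(OCOC)cc(OCOC)cc1OCOC | intermediate
22 | 1,3,5-tris(methoxymethoxy)-2-prenylbenzene | COCOc1cc(OCOC)c(CC=C(C)C)c(OCOC)c1 | intermediate
23 | [2,4,6-tris(methoxymethoxy)-3-prenylphenyl]lithium (not isolated) | [Li]c1c(OCOC)cc(OCOC)c(CC=C(C)C)c1OCOC | intermediate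
24 | 1,3,5-tris(methoxymethoxy)-2,4-diprenylbenzene | COCOc1cc(OCOC)c(CC=C(C)C)c(OCOC)c1CC=C(C)C | intermediate
25 | [2,4,6-tris(methoxymethoxy)-3,5-diprenylphenyl]lithium (not isolated) | [Li]c1c(OCOC)c(CC=C(C)C)c(OCOC)c(CC=C(C)C)c1OCOC | intermediate
26 | 2-[2-methoxy-3-prenyl-4-(THP-oxy)phenyl]-1-[2,4,6-tris(methoxymethoxy)-3,5-diprenylphenyl]ethan-1-one (racemic) | COCOc1c(CC=C(C)C)c(OCOC)c(CC=C(C)C)c(OCOC)c1C(=O)Cc1ccc(OC2CCCCO2)c(CC=C(C)C)c1OC | intermediate
27 | (E)-3-(dimethylamino)-2-[2-methoxy-3-prenyl-4-(THP-oxy)phenyl]-1-[2,4,6-tris(methoxymethoxy)-3,5-diprenylphenyl]prop-2-en-1-one (racemic) | COCOc1c(CC=C(C)C)c(OCOC)c(CC=C(C)C)c(OCOC)c1C(=O)/C(=C/N(C)C)c1ccc(OC2CCCCO2)c(CC=C(C)C)c1OC | intermediate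
28 | (E)-3-(dimethylamino)-2-(4-hydroxy-2-methoxy-3-prenylphenyl)-1-(2,4,6-trihydroxy-3,5-diprenylphenyl)prop-2-en-1-one (not isolated) | CN(C)/C=C(/C(=O)c1c(O)c(CC=C(C)C)c(O)c(CC=C(C)C)c1O)c1ccc(O)c(CC=C(C)C)c1OC | intermediate
29 | 5,7-dihydroxy-3-(4-hydroxy-2-methoxy-3-prenylphenyl)-6,8-diprenyl-4H-chromen-4-one (no stereocentres) | COc1c(-c2coc3c(CC=C(C)C)c(O)c(CC=C(C)C)c(O)c3c2=O)ccc(O)c1CC=C(C)C | target

**Step count.** Total: 15 steps. Longest linear sequence: 12 steps (steps 1–9, then 13–15); the ring A branch (steps 10–12) joins at step 13.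

**Steps most likely to fail**

Step 6. The enolsilylation may be incomplete, or DDQ may abstract hydride from the benzylic–allylic CH2 of the prenyl group once the ring is aromatic. The fallback moves the dehydrogenation to selenium chemistry and sets out from enol lactone 11. Deprotonation with LiN(i-Pr)2 in THF at −78 °C and trapping with PhSeCl should give 5-(phenylselanyl)-7-prenyl-3,3a,4,5-tetrahydro-1-benzofuran-2,6-dione F1. Oxidation with H2O2/pyridine in CH2Cl2 at 0 °C should give the selenoxide 5-(benzeneseleninyl)-7-prenyl-3,3a,4,5-tetrahydro-1-benzofuran-2,6-dione F2. Its syn-elimination leaves the cyclohexadienone tautomer of the phenol, so the route is rejoined at 14. A selenide formed at the lactone CH2 instead would eliminate towards C1' and tautomerise to the same phenol.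

Step 3. The ring may close through the C5' enolate onto the side-arm ester, or the vinyl ketone may polymerise before the malonate adds. The fallback separates ring formation from introduction of the arm and sets out from vinyl ketone 5. Michael addition of dimethyl malonate (NaOMe, MeOH) should give dimethyl 2-(7-methyl-3-oxooct-6-en-1-yl)propanedioate F3, which has no competing ester and cyclises on heating to methyl 3-prenyl-2,4-dioxocyclohexane-1-carboxylate F4. Its dianion (NaH, then LiN(i-Pr)2, THF, −78 °C) should be alkylated at the less stabilised carbanion C1' by methyl bromoacetate, which rejoins the route at 8.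

Step 15. While the last acetals are cleaved, a neighbouring phenol may add across a prenyl double bond (chroman formation), or methanol or HCl may add to the alkene. The fallback removes the acetals before ring closure under aprotic conditions and sets out from deoxybenzoin 26. ZnBr2 and n-PrSH in CH2Cl2 at 0 °C should transfer the MOM and THP groups to the thiol and give 2-(4-hydroxy-2-methoxy-3-prenylphenyl)-1-(2,4,6-trihydroxy-3,5-diprenylphenyl)ethan-1-one F5. Treatment with Me2NCH(OMe)2 in THF at rt to 50 °C should then form enaminone 28, which closes under these neutral conditions and rejoins the route at 29.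

**Further compounds**
F1 | step 6 | 5-(phenylselanyl)-7-prenyl-3,3a,4,5-tetrahydro-1-benzofuran-2,6-dione (mixture of diastereomers) | O=C1CC2CC([Se]c3ccccc3)C(=O)C(CC=C(C)C)=C2O1
F2 | step 6 | 5-(benzeneseleninyl)-7-prenyl-3,3a,4,5-tetrahydro-1-benzofuran-2,6-dione (mixture of diastereomers) | O=C1CC2CC([Se](=O)c3ccccc3)C(=O)C(CC=C(C)C)=C2O1
F3 | step 3 | dimethyl 2-(7-methyl-3-oxooct-6-en-1-yl)propanedioate | COC(=O)C(CCC(=O)CCC=C(C)C)C(=O)OC
F4 | step 3 | methyl 3-prenyl-2,4-dioxocyclohexane-1-carboxylate (racemic, enolisable) | COC(=O)C1CCC(=O)C(CC=C(C)C)C1=O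
F5 | step 15 | 2-(4-hydroxy-2-methoxy-3-prenylphenyl)-1-(2,4,6-trihydroxy-3,5-diprenylphenyl)ethan-1-one | COc1c(CC(=O)c2c(O)c(CC=C(C)C)c(O)c(CC=C(C)C)c2O)ccc(O)c1CC=C(C)C
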